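Abbreviations used throughout: TIPS = triisopropylsilyl; prenyl = 3-methylbut-2-enyl; ArB = 5-(3-methylbut-2-enyl)-2,4-bis(triisopropylsilyloxy)phenyl, the protected ring B. Isoflavonoid numbering is used, and pyranone positions are given with their future chromone numbers where it helps.

## The problem

Target 25 is a (3S)-isoflavanone: ring A (C4a to C8a) is fused to the dihydropyranone ring C, and C3 carries ring B, a 2,4-dihydroxy-5-prenylphenyl group. Ring A has a hydroxyl at C7 and a prenyl group at C6 but nothing at C5 or C8, and ring B repeats the same 2,4-dioxygenated 5-prenyl pattern. Direct prenylation of a finished resorcinol or 7-hydroxyisoflavonoid does not reach these positions cleanly, so each prenyl group has to be placed by construction. C3 is the only stereocentre; it is benzylic and α to the C4 ketone, so it is lost through the enol and through reversible opening of the O1–C2 bond. No other centre can control it, so it has to be set by a catalyst late in the route and followed only by near-neutral operations. Each prenyl group sits ortho to a phenol, so protic or Lewis acids close them to 2,2-dimethylchromans, and hydrogenation, halogens and peracids are excluded; this narrows the protecting groups to ones removed by buffered fluoride. The feature that opens the route is the resorcinol-type pattern of ring A: oxygen on C8a and C7, an unoxygenated C5, and the acyl carbon C4 on C4a, which is the pattern of a folded polyketide whose C5 carbonyl has been reduced. At the isoflavone oxidation level O1, C2, C3, C4, C4a and C8a form a 4-pyranone, and C8–C7–C6–C5 is then a β-keto aldehyde chain on that pyranone whose aldehyde carbon can be joined to C4a by an aldol condensation.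

## Retrosynthesis

**25 from 24.** The three O–Si bonds are cut last. Triisopropylsilyl ethers are preferred to acetal or benzyl ethers because they leave with buffered fluoride, which neither closes the prenyl phenols nor enolises C3. The precursor 24 is no simpler in skeleton, but it lets all earlier chemistry run on a compound without free phenols. The forward step has to keep the configuration at C3.

**24 from 23 and 21.** The C3–H bond is cut. Protonation of a preformed enolate under acidic conditions is preferred to asymmetric hydrogenation of C2=C3 (the prenyl alkenes are at risk) and to asymmetric α-arylation (the tertiary centre forms under base and racemises). The enolate is stored as allyl enol carbonate 23, which comes from conjugate reduction of the flat, achiral isoflavone 21 through enolate 22. The forward reaction must reduce 1,4 and not 1,2, and the palladium catalyst must choose the Re face of C3.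

**21 from 20, and 20 from 18.** After removal of the C7 silyl group, the C4a–C5 bond of ring A is cut and the aromatic ring is traced back to a C7 ketone and a C5 aldehyde (keto aldehyde 19, stored as dimethyl acetal 18). The neighbouring cuts (O1–C8a, C2–C3 or C3–C4, the deoxybenzoin logic) keep ring A as a starting material and leave the C6 prenylation unsolved. Here C6 is an sp3 carbon between two carbonyl-level carbons and takes its prenyl group by enolate alkylation, and C5 arrives as an aldehyde so that no deoxygenation is needed. The bicyclic chromone is reduced to a monocyclic pyranone with a side chain. The forward step needs pyranone C5 to act as a nucleophile under acid mild enough for the prenyl groups.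

**18 from 13 and 16; 16 from 14 and 3.** The C7–C8 bond is cut by a Claisen disconnection into the lateral anion 17 of methylpyranone 13 and ester 16. This is one step shorter than an aldol followed by oxidation and uses the known acidity of the pyranone methyl group. Ester 16 is cut at the C6–CH2 bond into the commercial acetal ester 14 and prenyl bromide 3. The forward acylation has to outrun proton transfer from the branched ester.

**13 from 10, and 10 from 8 and 9.** Ring C is opened at O1–C2 and at C4a–C8a: an acetyl unit is added to the methyl ketone of enaminone 10 (through 11 and 12) and the ring closes with loss of dimethylamine. Enaminone 10 is cut at C2–C3 into arylacetone 8 and the amide acetal 9. This builds the pyranone around the benzylic carbon of ring B and avoids a separate halopyranone and cross-coupling. The forward condensation must take place at the benzylic methylene and not at the methyl group of 8.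

**8 from 7, 5, 2 and 1.** The two benzylic bonds of ring B are cut back to the two C–Br bonds of 1, whose positions already match C1' and C5'. After silylation to 2, the first bromine is exchanged (aryllithium 4) and replaced by prenyl from 3 to give 5. The second is exchanged (aryllithium 6) and replaced by a three-carbon unit through epoxide opening (alcohol 7) and oxidation. The symmetry of 2 makes the first exchange unambiguous; the forward steps must keep the ortho-silyloxy aryllithiums cold.

## Roads not taken

**Alternative 1:** The cut is through both aryl–CH2 bonds (C6–CH2 and C5'–CH2) of a finished isoflavone. In the forward sense the dibromide A1 is coupled twice with the prenylstannane A2 under a zerovalent palladium–triphenylphosphine catalyst to give the tris(methoxymethyl) ether A3; no ring closes.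
- Merits: the isoflavone core of A1 is reached by long-proven chemistry, one operation places both side chains, and the route to the isoflavone stage is probably shorter than the chosen one.
- Weak points: both C–Br bonds are electron-rich and flanked by oxygen, so oxidative addition is slow. Allyl-type stannanes can transfer through the γ-carbon and give 1,1-dimethylallyl isomers. Tin is used in stoichiometric amount. The methoxymethyl groups need protic acid for removal, in the presence of two ortho-prenyl phenols and, if taken off at the end, of the enolisable C3.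
- Comparison: in precedent and step count for the core this road is the better one. Against it the chosen plan sets prenyl groups whose position is fixed by construction, silyl groups that leave under buffered fluoride, and freedom from tin. Both roads need the same reduction and protonation end-game for C3.

**Alternative 2:** The cut removes three bonds of ring A at once (C4a–C8a, C5–C6, C7–C8). In the forward sense the 1,7-diyne A4 (ynol ether on O1, ynone on C4) and the siloxyalkyne A5 are cyclotrimerised by a cationic monovalent rhodium–bisphosphine catalyst, closing rings A and C and giving A6, which is identical with 24.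
- Merits: three bonds and two rings in one step, high convergence, and direct arrival at the protected isoflavanone with no separate end-game.
- Weak points: C3 must already be set in A4, where it is benzylic and α to an ynone and therefore very easily lost. The ynol ether, the terminal ynone and A5 are all fragile. The orientation of A5 in the ring depends on push–pull matching alone, and homotrimerisation of A4 competes.
- Comparison: in bonds formed per step this road is clearly better. The chosen plan sets against it robust intermediates throughout and a stereocentre that is created only after the ring system is complete.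

**Alternative 3:** The cut is the C3–C4 bond. In the forward sense the racemic benzylic chloride A7, tethered through O1–C2 to a ring A aroyl chloride, is cyclised by a divalent nickel chloride precatalyst with a chiral bis(oxazoline) and manganese powder, closing ring C and setting C3 to give triacetate A8.
- Merits: ring closure and stereocentre in one enantioconvergent step from a racemate, and acetates that can be removed under nearly neutral conditions.
- Weak points: the chloride of A7 sits ortho and para to oxygen substituents and β to an aryloxy group, so ionisation and β-elimination of the aryloxide from the benzyl radical or benzylnickel species are likely. The reductive acyl–benzyl coupling has not been used to close a six-membered ketone ring. The 2,4-dioxygenated 5-prenylbenzoic acid of ring A still has to be made regioselectively.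
- Comparison: the end-game is shorter than the chosen one by about two steps, and that is a real advantage. The chosen plan sets against it a protonation whose reaction type is established on isoflavanone enolates, and a ring A built without any regiochemical question.

Key step: step 9

Assumption: the route is written for the enantiomer of the tert-butyl phosphinooxazoline that delivers the proton to the Re face of C3 (3S product); the sense of induction has to be confirmed on the first run.

## Route

Step 1
Reactants: 1 4,6-dibromoresorcinol
Product: 2 1,5-dibromo-2,4-bis(triisopropylsilyloxy)benzene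
Conditions: TIPSCl, imidazole, DMF, rt
Reagents that add atoms: triisopropylsilyl chloride, CC(C)[Si](Cl)(C(C)C)C(C)C
Why: Silylation of both phenols; the bulky aryl silyl ethers tolerate the organolithium and amide-base steps that follow and leave with fluoride at the end.

Step 2
Reactants: 2 1,5-dibromo-2,4-bis(triisopropylsilyloxy)benzene; 3 prenyl bromide (1-bromo-3-methylbut-2-ene)
Product: 5 1-bromo-5-(3-methylbut-2-enyl)-2,4-bis(triisopropylsilyloxy)benzene, via aryllithium 4 (not isolated)
Conditions: n-BuLi (1.0 equiv), THF, –78 °C; CuBr·SMe2 (10 mol %), 3, –78 to –30 °C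
Reagents that add atoms: none
Why: Bromine–lithium exchange on the symmetric dibromide should stop after one exchange because the aryl anion deactivates the second bromide; allylic substitution catalysed by monovalent copper should occur at the primary carbon of 3 and give the linear prenyl arene. The anion is kept at –78 °C, where the 1,3 shift of the bulky silyl group from oxygen to carbon is slow.

Step 3
Reactants: 5 1-bromo-5-(3-methylbut-2-enyl)-2,4-bis(triisopropylsilyloxy)benzene
Product: 7 racemic 1-ArB-propan-2-ol, via aryllithium 6 (not isolated)
Conditions: n-BuLi, THF, –78 °C; (±)-2-methyloxirane, BF3·OEt2, –78 °C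
Reagents that add atoms: racemic 2-methyloxirane (propylene oxide), CC1CO1
Why: Second bromine–lithium exchange, then BF3-assisted epoxide opening by the aryllithium at the less hindered carbon, which is fast at –78 °C; the racemic carbinol centre is removed in step 4.

Step 4
Reactants: 7 racemic 1-ArB-propan-2-ol
Product: 8 1-ArB-propan-2-one
Conditions: Dess–Martin periodinane, NaHCO3, CH2Cl2, 0 °C to rt
Reagents that add atoms: none
Why: Dess–Martin oxidation of a secondary alcohol under buffered, non-acidic conditions that leave the prenyl alkene and the silyl ethers untouched.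

Step 5
Reactants: 8 1-ArB-propan-2-one; 9 N,N-dimethylformamide dimethyl acetal
Product: 10 (E)-4-(dimethylamino)-3-ArB-but-3-en-2-one
Conditions: 9 (3 equiv), toluene, 90 °C
Reagents that add atoms: none
Why: Enaminone formation by condensation of the amide acetal with the more acidic benzylic methylene of the arylacetone, the usual site for 1-arylpropan-2-ones; the alkene geometry is of no consequence.

Step 6
Reactants: 10 (E)-4-(dimethylamino)-3-ArB-but-3-en-2-one
Product: 13 6-methyl-3-ArB-pyran-4-one, via lithium enolate 11 (not isolated), via enaminodiketone 12 (not isolated)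
Conditions: LiN(SiMe3)2 (2.5 equiv), THF, –78 °C; AcCl, –78 °C; then AcOH, 50 °C
Reagents that add atoms: acetyl chloride, CC(=O)Cl
Why: Claisen-type C-acylation of the methyl ketone enolate (the second equivalent of base takes up the acidic diketone), then acid-induced addition–elimination in which the enol oxygen of the new acetyl group adds to the enaminone carbon and dimethylamine leaves. This is the standard enaminone route to 4-pyranones, and acetic acid is mild enough for the prenyl group.

Step 7
Reactants: 14 methyl 3,3-dimethoxypropanoate; 3 prenyl bromide (1-bromo-3-methylbut-2-ene)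
Product: 16 racemic methyl 2-(dimethoxymethyl)-5-methylhex-4-enoate, via lithium ester enolate 15 (not isolated)
Conditions: LiN(i-Pr)2, THF, –78 °C; 3, DMPU, –78 to –40 °C
Reagents that add atoms: none
Why: Ester enolate alkylation with a reactive allylic bromide; at –78 °C loss of methoxide from the β-position of the enolate should be slower than alkylation.

Step 8
Reactants: 13 6-methyl-3-ArB-pyran-4-one; 16 racemic methyl 2-(dimethoxymethyl)-5-methylhex-4-enoate
Product: 18 racemic 6-[3-(dimethoxymethyl)-6-methyl-2-oxohept-5-enyl]-3-ArB-pyran-4-one, via lithium dienolate 17 (not isolated)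
Conditions: LiN(SiMe3)2 (2.2 equiv), THF, –78 °C; 16 (1.5 equiv), –78 to –20 °C; aq. NH4Cl
Reagents that add atoms: none
Why: Lateral (vinylogous) deprotonation of the 2-methyl-4-pyranone and Claisen acylation of the exocyclic carbon of dienolate 17 by the ester. The second equivalent of base deprotonates the product at C8, a position from which methoxide cannot be eliminated.

Step 9
Reactants: 18 racemic 6-[3-(dimethoxymethyl)-6-methyl-2-oxohept-5-enyl]-3-ArB-pyran-4-one
Product: 20 7-hydroxy-6-(3-methylbut-2-enyl)-3-ArB-chromen-4-one, via keto aldehyde 19 (not isolated)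
Conditions: AcOH/THF/H2O (3:1:1), 55 °C, 0.01 M
Reagents that add atoms: none
Why: Proposed new method: aqueous acetic acid should hydrolyse the acetal to keto aldehyde 19, whose C7 ketone enolises towards the doubly activated C8 methylene to give a dienol conjugated with the pyranone C5=C6 bond, so that pyranone C5 (future C4a), pushed by the enol oxygen and by O1, attacks the protonated aldehyde carbon (future C5) in a vinylogous aldol addition; the closest known reaction type is the biomimetic aldol condensation and aromatisation of pyranone-masked poly-β-carbonyl chains to resorcinols, where the nucleophile is an open-chain methylene and not a pyranone ring carbon. Ring A closes through the C4a–C5 bond in a 6-(enolexo)-exo-trig mode, with the enol double bond outside the new ring and the aldehyde C=O exocyclic to it. Loss of water from the aldol and enolisation of the C7 ketone then give the phenol, and because O1 and the C4 carbonyl are already in place the chromone appears in the same operation. No stereocentre is formed, and the racemic centre of 18 becomes the sp2 carbon C6. The step needs site selectivity: the pyranone holds C2 as an enol ether so that the C8 methylene has no second aldehyde to condense with, C8 could reach C5 only through a four-membered ring, and only the C4a–C5 closure gives a six-membered ring that can aromatise, which makes it irreversible. It also needs chemoselectivity: acetic acid is too weak to protonate the prenyl double bonds or cleave aryl silyl ethers, so the new C7 phenol should not close onto the C6 prenyl group, and high dilution holds back intermolecular condensation.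

Step 10
Reactants: 20 7-hydroxy-6-(3-methylbut-2-enyl)-3-ArB-chromen-4-one
Product: 21 6-(3-methylbut-2-enyl)-3-ArB-7-(triisopropylsilyloxy)chromen-4-one
Conditions: TIPSCl, imidazole, DMF, rt
Reagents that add atoms: triisopropylsilyl chloride, CC(C)[Si](Cl)(C(C)C)C(C)C
Why: Silylation of the C7 phenol removes the acidic proton, which would consume hydride and deactivate the chromone as its vinylogous carboxylate in step 11.

Step 11
Reactants: 21 6-(3-methylbut-2-enyl)-3-ArB-7-(triisopropylsilyloxy)chromen-4-one
Product: 23 allyl 6-(3-methylbut-2-enyl)-3-ArB-7-(triisopropylsilyloxy)-2H-chromen-4-yl carbonate, via lithium enolate 22 (not isolated)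
Conditions: LiBH(s-Bu)3 (1.1 equiv), THF, –78 °C; allyl chloroformate, –78 to 0 °C
Reagents that add atoms: allyl chloroformate, C=CCOC(=O)Cl
Why: Conjugate (1,4) hydride addition of the hindered borohydride to the chromone enone, a known way from isoflavones to isoflavanone enolates, followed by O-acylation of the fully substituted enolate with the chloroformate (reductive enolate trapping). The cold enolate should not open at O1–C2.

Step 12
Reactants: 23 allyl 6-(3-methylbut-2-enyl)-3-ArB-7-(triisopropylsilyloxy)-2H-chromen-4-yl carbonate
Product: 24 (3S)-6-(3-methylbut-2-enyl)-3-ArB-7-(triisopropylsilyloxy)chroman-4-one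
Conditions: Pd2(dba)3 (5 mol %), t-Bu-PHOX (12.5 mol %, the enantiomer that delivers the 3S product), Meldrum's acid (2.5 equiv), 1,4-dioxane, rt
Reagents that add atoms: none
Why: Palladium-catalysed decarboxylative enantioselective protonation: zerovalent palladium ionises the allyl carbonate, CO2 is lost, and the enolate bound to or paired with the chiral allylpalladium–phosphinooxazoline unit is protonated by Meldrum's acid, which also takes up the allyl group. Delivery of the proton to the Re face of C3 gives 3S; the reaction type is established for α-aryl cyclic ketones including isoflavanones, and the acidic medium should protect the new centre.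

Step 13
Reactants: 24 (3S)-6-(3-methylbut-2-enyl)-3-ArB-7-(triisopropylsilyloxy)chroman-4-one
Product: 25 (3S)-3-[2,4-dihydroxy-5-(3-methylbut-2-enyl)phenyl]-7-hydroxy-6-(3-methylbut-2-enyl)chroman-4-one
Conditions: Bu4NF/AcOH (1:1, 4 equiv), THF, 0 °C
Reagents that add atoms: none
Why: Fluoride-mediated desilylation of the three aryl silyl ethers; acetic acid buffers the phenoxides so that C3 is neither enolised nor opened at O1–C2, and no acid strong enough to cyclise the prenyl phenols is present.

## Compound list

(ArB as defined at the top; the SMILES give the full structures.)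

1 | 4,6-dibromoresorcinol | Oc1cc(O)c(Br)cc1Br | starting material
2 | 1,5-dibromo-2,4-bis(triisopropylsilyloxy)benzene | Brc1cc(Br)c(O[Si](C(C)C)(C(C)C)C(C)C)cc1O[Si](C(C)C)(C(C)C)C(C)C | intermediate
3 | prenyl bromide (1-bromo-3-methylbut-2-ene) | CC(C)=CCBr | starting material
4 | [5-bromo-2,4-bis(triisopropylsilyloxy)phenyl]lithium (formed in the flask) | [Li]c1cc(Br)c(O[Si](C(C)C)(C(C)C)C(C)C)cc1O[Si](C(C)C)(C(C)C)C(C)C | intermediate
5 | 1-bromo-5-(3-methylbut-2-enyl)-2,4-bis(triisopropylsilyloxy)benzene | CC(C)=CCc1cc(Br)c(O[Si](C(C)C)(C(C)C)C(C)C)cc1O[Si](C(C)C)(C(C)C)C(C)C | intermediate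
6 | [5-(3-methylbut-2-enyl)-2,4-bis(triisopropylsilyloxy)phenyl]lithium (formed in the flask) | [Li]c1cc(CC=C(C)C)c(O[Si](C(C)C)(C(C)C)C(C)C)cc1O[Si](C(C)C)(C(C)C)C(C)C | intermediate
7 | racemic 1-ArB-propan-2-ol | CC(O)Cc1cc(CC=C(C)C)c(O[Si](C(C)C)(C(C)C)C(C)C)cc1O[Si](C(C)C)(C(C)C)C(C)C | intermediate
8 | 1-ArB-propan-2-one | CC(=O)Cc1cc(CC=C(C)C)c(O[Si](C(C)C)(C(C)C)C(C)C)cc1O[Si](C(C)C)(C(C)C)C(C)C | intermediate
9 | N,N-dimethylformamide dimethyl acetal | COC(OC)N(C)C | starting material
10 | (E)-4-(dimethylamino)-3-ArB-but-3-en-2-one | CC(=O)/C(=C/N(C)C)c1cc(CC=C(C)C)c(O[Si](C(C)C)(C(C)C)C(C)C)cc1O[Si](C(C)C)(C(C)C)C(C)C | intermediate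
11 | lithium (E)-4-(dimethylamino)-3-ArB-buta-1,3-dien-2-olate (formed in the flask) | [Li]OC(=C)/C(=C/N(C)C)c1cc(CC=C(C)C)c(O[Si](C(C)C)(C(C)C)C(C)C)cc1O[Si](C(C)C)(C(C)C)C(C)C | intermediate
12 | (E)-6-(dimethylamino)-5-ArB-hex-5-ene-2,4-dione (formed in the flask) | CC(=O)CC(=O)/C(=C/N(C)C)c1cc(CC=C(C)C)c(O[Si](C(C)C)(C(C)C)C(C)C)cc1O[Si](C(C)C)(C(C)C)C(C)C | intermediate
13 | 6-methyl-3-ArB-pyran-4-one | Cc1cc(=O)c(-c2cc(CC=C(C)C)c(O[Si](C(C)C)(C(C)C)C(C)C)cc2O[Si](C(C)C)(C(C)C)C(C)C)co1 | intermediate
14 | methyl 3,3-dimethoxypropanoate | COC(OC)CC(=O)OC | starting material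
15 | lithium 1,3,3-trimethoxyprop-1-en-1-olate (formed in the flask) | COC(OC)C=C(O[Li])OC | intermediate
16 | racemic methyl 2-(dimethoxymethyl)-5-methylhex-4-enoate | COC(OC)C(CC=C(C)C)C(=O)OC | intermediate
17 | lithium 2-methylidene-5-ArB-2H-pyran-4-olate (formed in the flask) | C=C1C=C(O[Li])C(-c2cc(CC=C(C)C)c(O[Si](C(C)C)(C(C)C)C(C)C)cc2O[Si](C(C)C)(C(C)C)C(C)C)=CO1 | intermediate
18 | racemic 6-[3-(dimethoxymethyl)-6-methyl-2-oxohept-5-enyl]-3-ArB-pyran-4-one | COC(OC)C(CC=C(C)C)C(=O)Cc1cc(=O)c(-c2cc(CC=C(C)C)c(O[Si](C(C)C)(C(C)C)C(C)C)cc2O[Si](C(C)C)(C(C)C)C(C)C)co1 | intermediate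
19 | racemic 2-(3-methylbut-2-enyl)-3-oxo-4-(4-oxo-5-ArB-pyran-2-yl)butanal (formed in the flask) | O=CC(CC=C(C)C)C(=O)Cc1cc(=O)c(-c2cc(CC=C(C)C)c(O[Si](C(C)C)(C(C)C)C(C)C)cc2O[Si](C(C)C)(C(C)C)C(C)C)co1 | intermediate
20 | 7-hydroxy-6-(3-methylbut-2-enyl)-3-ArB-chromen-4-one | CC(C)=CCc1cc2c(cc1O)occ(-c1cc(CC=C(C)C)c(O[Si](C(C)C)(C(C)C)C(C)C)cc1O[Si](C(C)C)(C(C)C)C(C)C)c2=O | intermediate
21 | 6-(3-methylbut-2-enyl)-3-ArB-7-(triisopropylsilyloxy)chromen-4-one | CC(C)=CCc1cc2c(cc1O[Si](C(C)C)(C(C)C)C(C)C)occ(-c1cc(CC=C(C)C)c(O[Si](C(C)C)(C(C)C)C(C)C)cc1O[Si](C(C)C)(C(C)C)C(C)C)c2=O | intermediate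
22 | lithium 6-(3-methylbut-2-enyl)-3-ArB-7-(triisopropylsilyloxy)-2H-chromen-4-olate (formed in the flask) | [Li]OC1=C(c2cc(CC=C(C)C)c(O[Si](C(C)C)(C(C)C)C(C)C)cc2O[Si](C(C)C)(C(C)C)C(C)C)COc2cc(O[Si](C(C)C)(C(C)C)C(C)C)c(CC=C(C)C)cc12 | intermediate
23 | allyl 6-(3-methylbut-2-enyl)-3-ArB-7-(triisopropylsilyloxy)-2H-chromen-4-yl carbonate | C=CCOC(=O)OC1=C(c2cc(CC=C(C)C)c(O[Si](C(C)C)(C(C)C)C(C)C)cc2O[Si](C(C)C)(C(C)C)C(C)C)COc2cc(O[Si](C(C)C)(C(C)C)C(C)C)c(CC=C(C)C)cc12 | intermediate
24 | (3S)-6-(3-methylbut-2-enyl)-3-ArB-7-(triisopropylsilyloxy)chroman-4-one | CC(C)=CCc1cc2c(cc1O[Si](C(C)C)(C(C)C)C(C)C)OC[C@H](c1cc(CC=C(C)C)c(O[Si](C(C)C)(C(C)C)C(C)C)cc1O[Si](C(C)C)(C(C)C)C(C)C)C2=O | intermediate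
25 | (3S)-3-[2,4-dihydroxy-5-(3-methylbut-2-enyl)phenyl]-7-hydroxy-6-(3-methylbut-2-enyl)chroman-4-one | CC(C)=CCc1cc2c(cc1O)OC[C@H](c1cc(CC=C(C)C)c(O)cc1O)C2=O | target

## Step count and risks

Total: 13 steps. Longest linear sequence: 12 steps (steps 1 to 6 and 8 to 13); step 7 is a one-step side branch.

**Step 9 (key step, proposed new method).** The most likely failure is that hydrolysis proceeds but the C–C bond does not form. Pyranone C5 is only a weak nucleophile, and the β-keto aldehyde rests as its conjugated enol, a poor electrophile. On forcing, intermolecular condensation or loss of the formyl group could take over.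

The fallback uses known reactions only and rests on the fact that rings A and B carry the same aryl unit. It sets out from aryllithium 6 and bromide 5 and returns to the route at 21. Aryllithium 6 is acetylated with N-methoxy-N-methylacetamide at –78 °C to give 1-ArB-ethanone F1. Palladium-catalysed ketone α-arylation of F1 with 5 (Pd2(dba)3, Xantphos, K3PO4, toluene, 80 °C) gives the deoxybenzoin 1,2-bis-ArB-ethanone F2. Condensation with 9 at 90 °C gives the enaminone (E)-3-(dimethylamino)-1,2-bis-ArB-prop-2-en-1-one F3. Bu4NF in THF then frees the phenols, and the ortho phenol of ring A adds to the enaminone carbon in a 6-endo closure and expels dimethylamine (the ring B phenol would need a 5-endo closure), which gives 3-[2,4-dihydroxy-5-(3-methylbut-2-enyl)phenyl]-7-hydroxy-6-(3-methylbut-2-enyl)chromen-4-one F4. Silylation of all three phenols with TIPSCl and imidazole gives 21.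

**Step 8.** The most likely failure is proton transfer from the α-position of the branched ester 16 to dienolate 17 or to excess amide base, instead of addition; the ester enolate would then lose methoxide, and the hindered ester reacts slowly in any case.

The fallback replaces acylation by aldol addition and oxidation. It sets out from 16 and 13 and returns at 18. Ester 16 is reduced with i-Bu2AlH at –78 °C to racemic 2-(dimethoxymethyl)-5-methylhex-4-enal F5. Addition of F5 to dienolate 17 (from 13 as in step 8) at –78 °C gives 6-[3-(dimethoxymethyl)-2-hydroxy-6-methylhept-5-enyl]-3-ArB-pyran-4-one F6 as a mixture of diastereomers. Dess–Martin oxidation buffered with NaHCO3 gives 18.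

**Step 12.** The most likely failure is insufficient facial selectivity in the protonation. An aryl group with only one ortho substituent differentiates the enolate faces less well, and background protonation by free Meldrum's acid is not selective.

The fallback sets C3 by dynamic kinetic resolution instead. It sets out from 21 and returns at 24. Asymmetric transfer hydrogenation of 21 with RuCl(p-cymene)[(S,S)-TsDPEN] in HCO2H/Et3N reduces the C2=C3 bond and then the ketone of the rapidly racemising isoflavanone. By the usual aryl ketone model this is expected to give the cis alcohol (3S,4S)-6-(3-methylbut-2-enyl)-3-ArB-7-(triisopropylsilyloxy)chroman-4-ol F7. Dess–Martin oxidation buffered with NaHCO3 returns the ketone 24 without touching C3.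

**Step 13.** The most likely failure is erosion of the configuration at C3 once fluoride generates phenoxides, through enolisation or reversible opening of the O1–C2 bond.

The fallback reverses the order so that nothing follows the creation of C3. It sets out from 23 and returns at 25. The silyl groups of 23, which has no stereocentre to lose, are removed with HF·pyridine in THF/pyridine at 0 °C to give allyl 3-[2,4-dihydroxy-5-(3-methylbut-2-enyl)phenyl]-7-hydroxy-6-(3-methylbut-2-enyl)-2H-chromen-4-yl carbonate F8. The conditions of step 12 applied to F8 then give 25 directly.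

## Further compounds

F1 | step 9 | 1-[5-(3-methylbut-2-enyl)-2,4-bis(triisopropylsilyloxy)phenyl]ethanone | CC(=O)c1cc(CC=C(C)C)c(O[Si](C(C)C)(C(C)C)C(C)C)cc1O[Si](C(C)C)(C(C)C)C(C)C
F2 | step 9 | 1,2-bis[5-(3-methylbut-2-enyl)-2,4-bis(triisopropylsilyloxy)phenyl]ethanone | O=C(Cc1cc(CC=C(C)C)c(O[Si](C(C)C)(C(C)C)C(C)C)cc1O[Si](C(C)C)(C(C)C)C(C)C)c1cc(CC=C(C)C)c(O[Si](C(C)C)(C(C)C)C(C)C)cc1O[Si](C(C)C)(C(C)C)C(C)C
F3 | step 9 | (E)-3-(dimethylamino)-1,2-bis[5-(3-methylbut-2-enyl)-2,4-bis(triisopropylsilyloxy)phenyl]prop-2-en-1-one | O=C(c1cc(CC=C(C)C)c(O[Si](C(C)C)(C(C)C)C(C)C)cc1O[Si](C(C)C)(C(C)C)C(C)C)/C(=C/N(C)C)c1cc(CC=C(C)C)c(O[Si](C(C)C)(C(C)C)C(C)C)cc1O[Si](C(C)C)(C(C)C)C(C)C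
F4 | step 9 | 3-[2,4-dihydroxy-5-(3-methylbut-2-enyl)phenyl]-7-hydroxy-6-(3-methylbut-2-enyl)chromen-4-one | CC(C)=CCc1cc2c(cc1O)occ(-c1cc(CC=C(C)C)c(O)cc1O)c2=O
F5 | step 8 | racemic 2-(dimethoxymethyl)-5-methylhex-4-enal | COC(OC)C(CC=C(C)C)C=O
F6 | step 8 | 6-[3-(dimethoxymethyl)-2-hydroxy-6-methylhept-5-enyl]-3-[5-(3-methylbut-2-enyl)-2,4-bis(triisopropylsilyloxy)phenyl]pyran-4-one (racemic mixture of diastereomers) | COC(OC)C(CC=C(C)C)C(O)Cc1cc(=O)c(-c2cc(CC=C(C)C)c(O[Si](C(C)C)(C(C)C)C(C)C)cc2O[Si](C(C)C)(C(C)C)C(C)C)co1
F7 | step 12 | (3S,4S)-6-(3-methylbut-2-enyl)-3-[5-(3-methylbut-2-enyl)-2,4-bis(triisopropylsilyloxy)phenyl]-7-(triisopropylsilyloxy)chroman-4-ol | CC(C)=CCc1cc2c(cc1O[Si](C(C)C)(C(C)C)C(C)C)OC[C@H](c1cc(CC=C(C)C)c(O[Si](C(C)C)(C(C)C)C(C)C)cc1O[Si](C(C)C)(C(C)C)C(C)C)[C@@H]2O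
F8 | step 13 | allyl 3-[2,4-dihydroxy-5-(3-methylbut-2-enyl)phenyl]-7-hydroxy-6-(3-methylbut-2-enyl)-2H-chromen-4-yl carbonate | C=CCOC(=O)OC1=C(c2cc(CC=C(C)C)c(O)cc2O)COc2cc(O)c(CC=C(C)C)cc12
A1 | alternative 1 | 6-bromo-3-[5-bromo-2,4-bis(methoxymethoxy)phenyl]-7-(methoxymethoxy)chromen-4-one | COCOc1cc2occ(-c3cc(Br)c(OCOC)cc3OCOC)c(=O)c2cc1Br
A2 | alternative 1 | tributyl(3-methylbut-2-enyl)stannane | CCCC[Sn](CCCC)(CCCC)CC=C(C)C
A3 | alternative 1 | 6-(3-methylbut-2-enyl)-3-[5-(3-methylbut-2-enyl)-2,4-bis(methoxymethoxy)phenyl]-7-(methoxymethoxy)chromen-4-one | COCOc1cc2occ(-c3cc(CC=C(C)C)c(OCOC)cc3OCOC)c(=O)c2cc1CC=C(C)C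
A4 | alternative 2 | (4S)-5-(ethynyloxy)-4-[5-(3-methylbut-2-enyl)-2,4-bis(triisopropylsilyloxy)phenyl]pent-1-yn-3-one | C#COC[C@H](c1cc(CC=C(C)C)c(O[Si](C(C)C)(C(C)C)C(C)C)cc1O[Si](C(C)C)(C(C)C)C(C)C)C(=O)C#C
A5 | alternative 2 | triisopropyl(5-methylhex-4-en-1-ynoxy)silane | CC(C)=CCC#CO[Si](C(C)C)(C(C)C)C(C)C
A6 | alternative 2 | (3S)-6-(3-methylbut-2-enyl)-3-[5-(3-methylbut-2-enyl)-2,4-bis(triisopropylsilyloxy)phenyl]-7-(triisopropylsilyloxy)chroman-4-one (identical with 24) | CC(C)=CCc1cc2c(cc1O[Si](C(C)C)(C(C)C)C(C)C)OC[C@H](c1cc(CC=C(C)C)c(O[Si](C(C)C)(C(C)C)C(C)C)cc1O[Si](C(C)C)(C(C)C)C(C)C)C2=O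
A7 | alternative 3 | racemic 4-acetoxy-2-[2-chloro-2-[2,4-diacetoxy-5-(3-methylbut-2-enyl)phenyl]ethoxy]-5-(3-methylbut-2-enyl)benzoyl chloride | CC(=O)Oc1cc(OCC(Cl)c2cc(CC=C(C)C)c(OC(C)=O)cc2OC(C)=O)c(C(=O)Cl)cc1CC=C(C)C
A8 | alternative 3 | (3S)-7-acetoxy-3-[2,4-diacetoxy-5-(3-methylbut-2-enyl)phenyl]-6-(3-methylbut-2-enyl)chroman-4-one | CC(C)=CCc1cc2c(cc1OC(C)=O)OC[C@H](c1cc(CC=C(C)C)c(OC(C)=O)cc1OC(C)=O)C2=O
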